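The earlier runs and the new flask are simulated on assumed constants, noise included.

The forms of E cannot add up to more than the E charged. E is a complex whose ligands D exchanges step by step, through X and G to Q. The X that no table shows is therefore the remainder of the balance on E: 47.2% at the end of violet and 43.1% at the end of teal. X is the largest share at the end of each of those two runs. Summer's D charge lies between theirs, so I take X as summer's leader.

all flasks: E 0.060 M

| flask | D | remark | time |
|---|---|---|---|
| ochre | 0.034 M | run made earlier |  |
| violet | 0.072 M | run made earlier |  |
| teal | 0.13 M | run made earlier |  |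
| summer | 0.0900 M |  | 5.0 h |
| spring | 0.180 M |  | 5.0 h |
| winter | 0.0300 M |  | 5.0 h |

- ochre (time / h: Q / %, G / %, E / %): 0.417: 0.4, 6.0, 73.7; 1.33: 1.2, 6.7, 65.6; 2.50: 0, 6.5, 60.7; 4.00: 1.4, 4.9, 58.9; 5.00: 0.3, 4.8, 57.7
- violet (time / h: Q / %, G / %, E / %): 0.417: 0, 16.1, 52.7; 0.833: 1.4, 16.1, 44.1; 1.33: 2.2, 14.8, 39.9; 2.50: 3.0, 13.5, 34.8; 5.00: 5.5, 13.1, 34.2
- teal (time / h: Q / %, G / %, E / %): 1.00: 7.9, 26.3, 20.0; 2.00: 11.4, 23.7, 17.6; 3.00: 15.8, 21.3, 17.5; 4.00: 19.2, 19.2, 18.0; 5.00: 21.9, 16.7, 18.3

(each reading ± 0.5 percentage points)

1. which of these holds the largest part of the E at the end of summer (E / Q / X / G)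
2. which of these holds the largest part of the E at the end of spring (E / Q / X / G)
3. which of these holds the largest part of the E at the end of winter (E / Q / X / G)
4. amount of Q at the end of summer, in percent of the E charged

- the numbers in the tables scatter with a standard deviation of 0.5 percentage points

For Q at the end of summer, I test each given number in turn. Summer's E charge is the same as in ochre, violet and teal, so these runs cannot show what an error in it costs. Summer stops at the time of teal's last row, and between teal's last rows the readings of Q grow as time to the power 0.639, so I take an error in summer's time to return scaled by that. Between violet and teal, the logarithm of the ratio of final Q over the logarithm of the ratio of D charges is 2.34. I call this reading the steepness of Q, its apparent order in D at fixed E and time. I take an error in summer's D charge to return multiplied by it, which outweighs the power of time. The scatter is 9.09% of violet's final Q, and ochre's final Q lies below the scatter, so I leave ochre out. Scaling violet's Q by the steepness, I commit to 9.27%.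

The forecast names X, Q and E as leaders of summer, spring and winter. It puts Q at 9%, within 7.5% to 11%, slightly below my figure. On spring it writes: “Q keeps growing and the steep dependence on D favours it”.

    E + D ⇌ L + X (K = 11.0, k = 0.830 M⁻¹ min⁻¹)
    X + D ⇌ L + G (K = 2.00, k = 1.60 M⁻¹ min⁻¹)
    G + D ⇌ L + Q (K = 140, k = 0.150 M⁻¹ min⁻¹)
    D ⇌ J (K = 1.50, k = 0.0320 min⁻¹)

Summer ends with Q at 9.75%, inside that range, and X leads at 48.2%; Q leads spring and E leads winter. Raising summer's D alone, Q has moved by 5 points at 0.108 M, where the steepness gives 5.1 points. Carried to a flask like summer but charged with 0.36 M of D, the steepness gives 249%, more than the E charged, and that flask ends with Q at 85.1%.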